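**Remark:** carotenoid numbering is used for the skeleton (C15' and C14' are the two CH atoms joined in step 25). Compounds 1, 7, 15, 19, 20, 29 and 37 (sold as an E/Z mixture, E isomer drawn) are taken as purchasable.

## Retrosynthetic overview

1. The last step is a Stille coupling at C15'–C14' of two unprotected halves: dienylstannane 24 (21 carbons, rings A and B) and tetraenyl iodide 43 (19 carbons, rings C and D). The feature that allows it: this is an sp2–sp2 single bond between the unsubstituted E-CH=CH end (C15=C15') of the arm on butenolide ring B and the E-CH=C(CH3) end (C14'=C13') of the arm on the epoxycyclohexane (rings C/D). No ring and no stereocentre sits at the junction, so tin on C15' and iodine on C14' suffice.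
2. Left half 24: ring B is closed by Pd/Cu alkynylation and 5-exo-dig lactonisation of (Z)-iodoacrylic acid 14 with enynol 15. Acid 14 comes from anti-carbomagnesiation of propargyl alcohol with the ring A Grignard reagent. C6 is set by CBS reduction and Johnson–Claisen chirality transfer, the ring A ketone by allylic oxidation, and C15' by a chromium stannyl-olefination.
3. Right half 43: ring C comes from actinol 29 (enol triflate, carbonylation), ring D from Sharpless epoxidation, and the chain from two Horner–Wadsworth–Emmons olefinations (nitrile phosphonate 37, iodoallyl phosphonate 28).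
4. Ring order: rings A and C are bought (1 and 29); ring D (oxirane) is formed in step 19, ring B (butenolide) in step 8; the nonaene is completed last.

Key step: step 25

## Route

### Left half (steps 1–11)

Step 1
Reactants: 1 2,4,4-trimethylcyclohex-2-en-1-one
Product: 2 (1S)-2,4,4-trimethylcyclohex-2-en-1-ol
Conditions: (R)-Me-CBS oxazaborolidine (10 mol%), catecholborane, toluene, −78 °C
Reagents that add atoms: none
Why: Corey–Bakshi–Shibata reduction, in which the oxazaborolidine places the larger alkenyl arm of the enone away from its boron substituent and delivers hydride to one face, so the (R)-catalyst should set the (S)-carbinol that later controls C6.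

Step 2
Reactants: 2 (1S)-2,4,4-trimethylcyclohex-2-en-1-ol
Product: 4 ethyl 2-[(1R)-2,6,6-trimethylcyclohex-2-en-1-yl]acetate, via mixed ketene acetal 3 (not isolated)
Conditions: MeC(OEt)3 (excess), EtCO2H (cat.), 140 °C, ethanol distilled off
Reagents that add atoms: triethyl orthoacetate CC(OCC)(OCC)OCC
Why: Johnson–Claisen rearrangement, whose [3,3] shift is suprafacial on the ring, so the new C–C bond forms on the face the C–O bond leaves and the (S)-carbinol is relayed into the (R)-stereocentre (carotenoid C6).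

Step 3
Reactants: 4 ethyl 2-[(1R)-2,6,6-trimethylcyclohex-2-en-1-yl]acetate
Product: 5 2-[(1R)-2,6,6-trimethylcyclohex-2-en-1-yl]ethan-1-ol
Conditions: LiAlH4, Et2O, 0 °C
Reagents that add atoms: none
Why: hydride reduction of the ester to the primary alcohol, which leaves the isolated trisubstituted alkene and the stereocentre untouched.

Step 4
Reactants: 5 2-[(1R)-2,6,6-trimethylcyclohex-2-en-1-yl]ethan-1-ol
Product: 6 (6R)-6-(2-bromoethyl)-1,5,5-trimethylcyclohex-1-ene
Conditions: CBr4, PPh3, CH2Cl2, 0 °C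
Reagents that add atoms: carbon tetrabromide BrC(Br)(Br)Br
Why: Appel bromination of the unbranched primary alcohol under neutral conditions (SN2 at CH2).

Step 5
Reactants: 6 (6R)-6-(2-bromoethyl)-1,5,5-trimethylcyclohex-1-ene; 7 prop-2-yn-1-ol
Product: 11 (2Z)-3-iodo-2-{2-[(1R)-2,6,6-trimethylcyclohex-2-en-1-yl]ethyl}prop-2-en-1-ol, via alkyl Grignard reagent 8 (not isolated), via bromomagnesium propargyl alkoxide 9 (not isolated), via alkenylmagnesium chelate 10 (not isolated)
Conditions: 6, Mg, THF, 45 °C; separately 7, EtMgBr (1.0 equiv), THF, 0 °C; the two solutions combined, CuI (10 mol%), 0 °C to rt; then I2, −20 °C to rt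
Reagents that add atoms: iodine [I][I]
Why: copper-catalysed anti-carbomagnesiation of the propargylic alkoxide, in which the alkyl group adds to the internal alkyne carbon and magnesium ends on the terminal carbon cis to CH2O in chelate 10, so iodinolysis with retention should fix the (Z)-iodoalkene (iodine cis to CH2OH).

Step 6
Reactants: 11 (2Z)-3-iodo-2-{2-[(1R)-2,6,6-trimethylcyclohex-2-en-1-yl]ethyl}prop-2-en-1-ol
Product: 13 (2Z)-3-iodo-2-{2-[(1R)-2,6,6-trimethylcyclohex-2-en-1-yl]ethyl}prop-2-enoic acid, via iodo enal 12 (not isolated)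
Conditions: TEMPO (10 mol%), PhI(OAc)2, CH2Cl2, rt; then NaClO2, NaH2PO4, 2-methylbut-2-ene, t-BuOH/H2O, 0 °C to rt
Reagents that add atoms: sodium chlorite [Na+].[O-]Cl=O
Why: oxoammonium (TEMPO) oxidation of the allylic alcohol to enal 12 and Pinnick oxidation in the same flask, both non-isomerising, so the Z geometry should be kept while 2-methylbut-2-ene shields the ring alkene from hypochlorite.

Step 7
Reactants: 13 (2Z)-3-iodo-2-{2-[(1R)-2,6,6-trimethylcyclohex-2-en-1-yl]ethyl}prop-2-enoic acid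
Product: 14 (2Z)-3-iodo-2-{2-[(1R)-2,6,6-trimethyl-4-oxocyclohex-2-en-1-yl]ethyl}prop-2-enoic acid
Conditions: Rh2(cap)4 (cap = caprolactamate, 1 mol%), t-BuOOH (70% aq.), 1,2-dichloroethane, 40 °C
Reagents that add atoms: tert-butyl hydroperoxide CC(C)(C)OO
Why: dirhodium-catalysed allylic C–H oxidation, in which hydrogen abstraction is favoured at the ring CH2 next to the electron-rich trisubstituted alkene (the position oxidised in α-ionone-type rings) while the CH2 next to the electron-poor iodoacrylic acid is deactivated, and the stereocentre is not involved.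

Step 8
Reactants: 14 (2Z)-3-iodo-2-{2-[(1R)-2,6,6-trimethyl-4-oxocyclohex-2-en-1-yl]ethyl}prop-2-enoic acid; 15 (2E)-3-methylpent-2-en-4-yn-1-ol
Product: 17 (5Z)-5-[(2E)-4-hydroxy-2-methylbut-2-en-1-ylidene]-3-{2-[(1R)-2,6,6-trimethyl-4-oxocyclohex-2-en-1-yl]ethyl}furan-2(5H)-one, via enynoic acid 16 (not isolated)
Conditions: Pd(PPh3)4 (5 mol%), CuI (10 mol%), Et3N, MeCN, rt, dark
Reagents that add atoms: none
Why: Sonogashira coupling at the vinyl iodide followed in the same pot by 5-exo-dig anti-addition of the cis-carboxylate across the metal-activated alkyne (tandem alkynylation–lactonisation), which closes ring B and should give the (Z)-ylidene while the E alkene of 15 is untouched.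

Step 9
Reactants: 17 (5Z)-5-[(2E)-4-hydroxy-2-methylbut-2-en-1-ylidene]-3-{2-[(1R)-2,6,6-trimethyl-4-oxocyclohex-2-en-1-yl]ethyl}furan-2(5H)-one
Product: 18 (2E,4Z)-3-methyl-4-[5-oxo-4-{2-[(1R)-2,6,6-trimethyl-4-oxocyclohex-2-en-1-yl]ethyl}furan-2(5H)-ylidene]but-2-enal
Conditions: MnO2 (activated, excess), CH2Cl2, rt, dark
Reagents that add atoms: none
Why: chemoselective MnO2 oxidation of the primary allylic (dienylic) alcohol to the conjugated aldehyde.

Step 10
Reactants: 19 tributyltin chloride; 20 dibromomethane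
Product: 22 tributyl(dibromomethyl)stannane, via dibromomethyllithium 21 (not isolated)
Conditions: 20, LiN(iPr)2, THF/Et2O, −95 °C; then 19, −95 °C to rt
Reagents that add atoms: none
Why: deprotonation of CH2Br2 to the carbenoid at very low temperature and its stannylation by nucleophilic substitution at tin.

Step 11
Reactants: 18 (2E,4Z)-3-methyl-4-[5-oxo-4-{2-[(1R)-2,6,6-trimethyl-4-oxocyclohex-2-en-1-yl]ethyl}furan-2(5H)-ylidene]but-2-enal; 22 tributyl(dibromomethyl)stannane
Product: 24 (5Z)-5-[(2E,4E)-2-methyl-5-(tributylstannyl)penta-2,4-dien-1-ylidene]-3-{2-[(1R)-2,6,6-trimethyl-4-oxocyclohex-2-en-1-yl]ethyl}furan-2(5H)-one, via tributyl(diiodomethyl)stannane 23 (not isolated)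
Conditions: CrCl2 (excess), LiI, THF/DMF, rt, dark
Reagents that add atoms: none
Why: Takai-type chromium-mediated olefination with a gem-dihalomethylstannane (halide exchange to 23, insertion of divalent chromium to a gem-dichromium reagent, addition and elimination), which is aldehyde-selective beside the enone and lactone and should give the (E)-alkenylstannane at C15=C15'.

### Iodoallyl phosphonate (steps 12–14)

Step 12
Reactants: 7 prop-2-yn-1-ol
Product: 26 (2E)-3-iodo-2-methylprop-2-en-1-ol, via alkenylalane 25 (not isolated)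
Conditions: AlMe3 (3 equiv), Cp2ZrCl2 (25 mol%), CH2Cl2, 0 °C to rt; then I2, THF, −30 to 0 °C
Reagents that add atoms: trimethylaluminium C[Al](C)C; iodine [I][I]
Why: zirconium-catalysed syn-methylalumination of the terminal alkyne (methyl to the internal carbon, aluminium to the terminal carbon) and iodinolysis with retention, which should give the (E)-iodoalkene.

Step 13
Reactants: 26 (2E)-3-iodo-2-methylprop-2-en-1-ol
Product: 27 (1E)-3-bromo-1-iodo-2-methylprop-1-ene
Conditions: PBr3, Et2O, 0 °C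
Reagents that add atoms: phosphorus tribromide BrP(Br)Br
Why: SN2 bromination of the primary allylic alcohol, to which the vinyl iodide is inert.

Step 14
Reactants: 27 (1E)-3-bromo-1-iodo-2-methylprop-1-ene
Product: 28 diethyl [(2E)-3-iodo-2-methylprop-2-en-1-yl]phosphonate
Conditions: P(OEt)3, neat, 100 °C
Reagents that add atoms: triethyl phosphite CCOP(OCC)OCC
Why: Michaelis–Arbuzov reaction of the allylic bromide.

### Right half (steps 15–24)

Step 15
Reactants: 29 (4R,6R)-4-hydroxy-2,2,6-trimethylcyclohexan-1-one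
Product: 30 (4R,6R)-4-[(tert-butyldimethylsilyl)oxy]-2,2,6-trimethylcyclohexan-1-one
Conditions: TBSCl, imidazole, DMF, rt
Reagents that add atoms: tert-butyldimethylsilyl chloride CC(C)(C)[Si](C)(C)Cl
Why: imidazole-promoted silylation of the secondary alcohol.

Step 16
Reactants: 30 (4R,6R)-4-[(tert-butyldimethylsilyl)oxy]-2,2,6-trimethylcyclohexan-1-one
Product: 32 (4R)-4-[(tert-butyldimethylsilyl)oxy]-2,6,6-trimethylcyclohex-1-en-1-yl trifluoromethanesulfonate, via potassium enolate 31 (not isolated)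
Conditions: KN(SiMe3)2, THF, −78 °C; then PhNTf2, −78 to 0 °C
Reagents that add atoms: N-phenylbis(trifluoromethanesulfonimide) O=S(=O)(N(c1ccccc1)S(=O)(=O)C(F)(F)F)C(F)(F)F
Why: deprotonation at the only enolisable α-position (the other α-carbon is quaternary) and O-triflation of the enolate, which erases the methyl-bearing stereocentre on purpose and leaves the silyloxy carbon untouched.

Step 17
Reactants: 32 (4R)-4-[(tert-butyldimethylsilyl)oxy]-2,6,6-trimethylcyclohex-1-en-1-yl trifluoromethanesulfonate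
Product: 33 methyl (4R)-4-[(tert-butyldimethylsilyl)oxy]-2,6,6-trimethylcyclohex-1-ene-1-carboxylate
Conditions: Pd(OAc)2 (5 mol%), PPh3 (10 mol%), CO (1 atm), MeOH, Et3N, DMF, 60 °C
Reagents that add atoms: carbon monoxide [C-]#[O+]; methanol CO
Why: palladium-catalysed methoxycarbonylation of the alkenyl triflate (oxidative addition, CO insertion, methanolysis).

Step 18
Reactants: 33 methyl (4R)-4-[(tert-butyldimethylsilyl)oxy]-2,6,6-trimethylcyclohex-1-ene-1-carboxylate
Product: 34 {(4R)-4-[(tert-butyldimethylsilyl)oxy]-2,6,6-trimethylcyclohex-1-en-1-yl}methanol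
Conditions: i-Bu2AlH (2.5 equiv), CH2Cl2, −78 °C
Reagents that add atoms: none
Why: i-Bu2AlH reduction of the conjugated ester to the allylic alcohol.

Step 19
Reactants: 34 {(4R)-4-[(tert-butyldimethylsilyl)oxy]-2,6,6-trimethylcyclohex-1-en-1-yl}methanol
Product: 35 {(1R,4S,6R)-4-[(tert-butyldimethylsilyl)oxy]-2,2,6-trimethyl-7-oxabicyclo[4.1.0]heptan-1-yl}methanol
Conditions: Ti(OiPr)4 (20 mol%), D-(−)-diethyl tartrate (24 mol%), t-BuOOH (decane), 4 Å sieves, CH2Cl2, −20 °C
Reagents that add atoms: tert-butyl hydroperoxide CC(C)(C)OO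
Why: Sharpless asymmetric epoxidation of the tetrasubstituted allylic alcohol, in which D-(−)-tartrate directs oxygen to the face anti to the silyloxy group (matched with the steric bias) and sets both oxirane stereocentres of ring D.

Step 20
Reactants: 35 {(1R,4S,6R)-4-[(tert-butyldimethylsilyl)oxy]-2,2,6-trimethyl-7-oxabicyclo[4.1.0]heptan-1-yl}methanol
Product: 36 (1S,4S,6R)-4-[(tert-butyldimethylsilyl)oxy]-2,2,6-trimethyl-7-oxabicyclo[4.1.0]heptane-1-carbaldehyde
Conditions: Pr4N[RuO4] (5 mol%), N-methylmorpholine N-oxide, 4 Å sieves, CH2Cl2, rt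
Reagents that add atoms: none
Why: Ley–Griffith oxidation of the neopentyl-type primary alcohol to the aldehyde without touching the oxirane (the descriptor at C1 changes only through CIP priorities).

Step 21
Reactants: 36 (1S,4S,6R)-4-[(tert-butyldimethylsilyl)oxy]-2,2,6-trimethyl-7-oxabicyclo[4.1.0]heptane-1-carbaldehyde; 37 diethyl (3-cyano-2-methylprop-2-en-1-yl)phosphonate
Product: 39 (2E,4E)-5-{(1S,4S,6R)-4-[(tert-butyldimethylsilyl)oxy]-2,2,6-trimethyl-7-oxabicyclo[4.1.0]heptan-1-yl}-3-methylpenta-2,4-dienenitrile, via sodium phosphonate carbanion 38 (not isolated)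
Conditions: 37, NaH, THF, 0 °C; then 36, 0 °C to rt
Reagents that add atoms: none
Why: Horner–Wadsworth–Emmons olefination of the non-enolisable aldehyde, which should give the (E)-C7'=C8' bond, the minor (9'Z) isomer that stems from the reagent being removed by chromatography.

Step 22
Reactants: 39 (2E,4E)-5-{(1S,4S,6R)-4-[(tert-butyldimethylsilyl)oxy]-2,2,6-trimethyl-7-oxabicyclo[4.1.0]heptan-1-yl}-3-methylpenta-2,4-dienenitrile
Product: 40 (2E,4E)-5-{(1S,4S,6R)-4-[(tert-butyldimethylsilyl)oxy]-2,2,6-trimethyl-7-oxabicyclo[4.1.0]heptan-1-yl}-3-methylpenta-2,4-dienal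
Conditions: i-Bu2AlH (1.3 equiv), toluene, −78 °C; then wet SiO2, 0 °C
Reagents that add atoms: water O
Why: partial reduction of the nitrile to the N-aluminated aldimine and near-neutral hydrolysis to the aldehyde, the low temperature and mild hydrolysis sparing the vinyl oxirane.

Step 23
Reactants: 40 (2E,4E)-5-{(1S,4S,6R)-4-[(tert-butyldimethylsilyl)oxy]-2,2,6-trimethyl-7-oxabicyclo[4.1.0]heptan-1-yl}-3-methylpenta-2,4-dienal; 28 diethyl [(2E)-3-iodo-2-methylprop-2-en-1-yl]phosphonate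
Product: 42 tert-butyl({(1S,4S,6R)-1-[(1E,3E,5E,7E)-8-iodo-3,7-dimethylocta-1,3,5,7-tetraen-1-yl]-2,2,6-trimethyl-7-oxabicyclo[4.1.0]heptan-4-yl}oxy)dimethylsilane, via sodium phosphonate carbanion 41 (not isolated)
Conditions: 28, NaN(SiMe3)2, THF, −78 °C; then 40, −78 to 0 °C, dark
Reagents that add atoms: none
Why: Horner–Wadsworth–Emmons olefination with the allylic phosphonate anion, which should form the (E)-C11'=C12' bond and carries the (E)-iodoalkene in unchanged.

Step 24
Reactants: 42 tert-butyl({(1S,4S,6R)-1-[(1E,3E,5E,7E)-8-iodo-3,7-dimethylocta-1,3,5,7-tetraen-1-yl]-2,2,6-trimethyl-7-oxabicyclo[4.1.0]heptan-4-yl}oxy)dimethylsilane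
Product: 43 (1S,4S,6R)-1-[(1E,3E,5E,7E)-8-iodo-3,7-dimethylocta-1,3,5,7-tetraen-1-yl]-2,2,6-trimethyl-7-oxabicyclo[4.1.0]heptan-4-ol
Conditions: Bu4NF, THF, 0 °C to rt, dark
Reagents that add atoms: none
Why: fluoride-induced cleavage of the silyl ether, during which the iodoalkene cannot eliminate (C13' bears no hydrogen) and the oxirane is inert.

### Union of the halves

Step 25
Reactants: 24 (5Z)-5-[(2E,4E)-2-methyl-5-(tributylstannyl)penta-2,4-dien-1-ylidene]-3-{2-[(1R)-2,6,6-trimethyl-4-oxocyclohex-2-en-1-yl]ethyl}furan-2(5H)-one; 43 (1S,4S,6R)-1-[(1E,3E,5E,7E)-8-iodo-3,7-dimethylocta-1,3,5,7-tetraen-1-yl]-2,2,6-trimethyl-7-oxabicyclo[4.1.0]heptan-4-ol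
Product: 44 CNP0251552.1 (target)
Conditions: Pd2(dba)3 (5 mol%), AsPh3 (40 mol%), degassed NMP, rt to 40 °C, argon, dark
Reagents that add atoms: none
Why: Stille cross-coupling, in which zerovalent palladium inserts into the C14'–I bond of 43, the C15' alkenyl group of 24 passes from tin to palladium and reductive elimination forms the C15'–C14' bond; the closest known reaction type is the palladium-catalysed union of polyenyl stannanes with polyenyl iodides used for carotenoid polyenes. No ring is closed and no stereocentre is created, so the four stereocentres are carried in unchanged. The E geometries at C15=C15' and C14'=C13' are fixed in 24 and 43 and should be transferred with retention, because oxidative addition and transmetalation at sp2 carbon are stereoretentive. The step needs cross- over homo-coupling and tolerance of the free hydroxyl, the vinyl oxirane, the enol lactone and the enone; the neutral, base-free conditions near room temperature secure this, and the weakly donating AsPh3 speeds transmetalation of the electron-poor dienylstannane. Light and oxygen are excluded to keep the nonaene all-E.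

## Compound list

1 | 2,4,4-trimethylcyclohex-2-en-1-one | CC1=CC(C)(C)CCC1=O | starting material
2 | (1S)-2,4,4-trimethylcyclohex-2-en-1-ol | O[C@@H]1C(C)=CC(C)(C)CC1 | intermediate
3 | 1-ethoxy-1-{[(1S)-2,4,4-trimethylcyclohex-2-en-1-yl]oxy}ethene (mixed ketene acetal) | C=C(OCC)O[C@@H]1C(C)=CC(C)(C)CC1 | intermediate
4 | ethyl 2-[(1R)-2,6,6-trimethylcyclohex-2-en-1-yl]acetate | CCOC(=O)C[C@H]1C(C)=CCCC1(C)C | intermediate
5 | 2-[(1R)-2,6,6-trimethylcyclohex-2-en-1-yl]ethan-1-ol | OCC[C@H]1C(C)=CCCC1(C)C | intermediate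
6 | (6R)-6-(2-bromoethyl)-1,5,5-trimethylcyclohex-1-ene | BrCC[C@H]1C(C)=CCCC1(C)C | intermediate
7 | prop-2-yn-1-ol | C#CCO | starting material
8 | {2-[(1R)-2,6,6-trimethylcyclohex-2-en-1-yl]ethyl}magnesium bromide | CC1=CCCC(C)(C)[C@H]1CC[Mg]Br | intermediate
9 | bromomagnesium prop-2-yn-1-olate | C#CCO[Mg]Br | intermediate
10 | 4-{2-[(1R)-2,6,6-trimethylcyclohex-2-en-1-yl]ethyl}-2,5-dihydro-1,2-oxamagnesole | CC1=CCCC(C)(C)[C@H]1CCC1=C[Mg]OC1 | intermediate
11 | (2Z)-3-iodo-2-{2-[(1R)-2,6,6-trimethylcyclohex-2-en-1-yl]ethyl}prop-2-en-1-ol | OC/C(CC[C@H]1C(C)=CCCC1(C)C)=C\I | intermediate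
12 | (2Z)-3-iodo-2-{2-[(1R)-2,6,6-trimethylcyclohex-2-en-1-yl]ethyl}prop-2-enal | O=C/C(CC[C@H]1C(C)=CCCC1(C)C)=C\I | intermediate
13 | (2Z)-3-iodo-2-{2-[(1R)-2,6,6-trimethylcyclohex-2-en-1-yl]ethyl}prop-2-enoic acid | OC(=O)/C(CC[C@H]1C(C)=CCCC1(C)C)=C\I | intermediate
14 | (2Z)-3-iodo-2-{2-[(1R)-2,6,6-trimethyl-4-oxocyclohex-2-en-1-yl]ethyl}prop-2-enoic acid | OC(=O)/C(CC[C@H]1C(C)=CC(=O)CC1(C)C)=C\I | intermediate
15 | (2E)-3-methylpent-2-en-4-yn-1-ol | C#C/C(C)=C/CO | starting material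
16 | (2Z,6E)-8-hydroxy-6-methyl-2-{2-[(1R)-2,6,6-trimethyl-4-oxocyclohex-2-en-1-yl]ethyl}octa-2,6-dien-4-ynoic acid | OC(=O)/C(CC[C@H]1C(C)=CC(=O)CC1(C)C)=C\C#C/C(C)=C/CO | intermediate
17 | (5Z)-5-[(2E)-4-hydroxy-2-methylbut-2-en-1-ylidene]-3-{2-[(1R)-2,6,6-trimethyl-4-oxocyclohex-2-en-1-yl]ethyl}furan-2(5H)-one | CC1=CC(=O)CC(C)(C)[C@H]1CCC1=C/C(=C/C(C)=C/CO)OC1=O | intermediate
18 | (2E,4Z)-3-methyl-4-[5-oxo-4-{2-[(1R)-2,6,6-trimethyl-4-oxocyclohex-2-en-1-yl]ethyl}furan-2(5H)-ylidene]but-2-enal | CC1=CC(=O)CC(C)(C)[C@H]1CCC1=C/C(=C/C(C)=C/C=O)OC1=O | intermediate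
19 | tributyltin chloride | CCCC[Sn](Cl)(CCCC)CCCC | starting material
20 | dibromomethane | BrCBr | starting material
21 | dibromomethyllithium | [Li]C(Br)Br | intermediate
22 | tributyl(dibromomethyl)stannane | CCCC[Sn](CCCC)(CCCC)C(Br)Br | intermediate
23 | tributyl(diiodomethyl)stannane | CCCC[Sn](CCCC)(CCCC)C(I)I | intermediate
24 | (5Z)-5-[(2E,4E)-2-methyl-5-(tributylstannyl)penta-2,4-dien-1-ylidene]-3-{2-[(1R)-2,6,6-trimethyl-4-oxocyclohex-2-en-1-yl]ethyl}furan-2(5H)-one | CC1=CC(=O)CC(C)(C)[C@H]1CCC1=C/C(=C/C(C)=C/C=C/[Sn](CCCC)(CCCC)CCCC)OC1=O | intermediate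
25 | {(1E)-3-[(dimethylalumanyl)oxy]-2-methylprop-1-en-1-yl}dimethylalumane | C[Al](C)OC/C(C)=C/[Al](C)C | intermediate
26 | (2E)-3-iodo-2-methylprop-2-en-1-ol | OC/C(C)=C/I | intermediate
27 | (1E)-3-bromo-1-iodo-2-methylprop-1-ene | BrC/C(C)=C/I | intermediate
28 | diethyl [(2E)-3-iodo-2-methylprop-2-en-1-yl]phosphonate | CCOP(=O)(OCC)C/C(C)=C/I | intermediate
29 | (4R,6R)-4-hydroxy-2,2,6-trimethylcyclohexan-1-one (actinol) | O=C1[C@H](C)C[C@@H](O)CC1(C)C | starting material
30 | (4R,6R)-4-[(tert-butyldimethylsilyl)oxy]-2,2,6-trimethylcyclohexan-1-one | O=C1[C@H](C)C[C@@H](O[Si](C)(C)C(C)(C)C)CC1(C)C | intermediate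
31 | potassium (4R)-4-[(tert-butyldimethylsilyl)oxy]-2,6,6-trimethylcyclohex-1-en-1-olate | [K+].[O-]C1=C(C)C[C@@H](O[Si](C)(C)C(C)(C)C)CC1(C)C | intermediate
32 | (4R)-4-[(tert-butyldimethylsilyl)oxy]-2,6,6-trimethylcyclohex-1-en-1-yl trifluoromethanesulfonate | FC(F)(F)S(=O)(=O)OC1=C(C)C[C@@H](O[Si](C)(C)C(C)(C)C)CC1(C)C | intermediate
33 | methyl (4R)-4-[(tert-butyldimethylsilyl)oxy]-2,6,6-trimethylcyclohex-1-ene-1-carboxylate | COC(=O)C1=C(C)C[C@@H](O[Si](C)(C)C(C)(C)C)CC1(C)C | intermediate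
34 | {(4R)-4-[(tert-butyldimethylsilyl)oxy]-2,6,6-trimethylcyclohex-1-en-1-yl}methanol | OCC1=C(C)C[C@@H](O[Si](C)(C)C(C)(C)C)CC1(C)C | intermediate
35 | {(1R,4S,6R)-4-[(tert-butyldimethylsilyl)oxy]-2,2,6-trimethyl-7-oxabicyclo[4.1.0]heptan-1-yl}methanol | OC[C@@]12O[C@]1(C)C[C@@H](O[Si](C)(C)C(C)(C)C)CC2(C)C | intermediate
36 | (1S,4S,6R)-4-[(tert-butyldimethylsilyl)oxy]-2,2,6-trimethyl-7-oxabicyclo[4.1.0]heptane-1-carbaldehyde | O=C[C@@]12O[C@]1(C)C[C@@H](O[Si](C)(C)C(C)(C)C)CC2(C)C | intermediate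
37 | diethyl (3-cyano-2-methylprop-2-en-1-yl)phosphonate (E/Z mixture, E drawn) | CCOP(=O)(OCC)C/C(C)=C/C#N | starting material
38 | sodium salt of the carbanion of 37 | [Na+].CCOP(=O)(OCC)[CH-]C(C)=CC#N | intermediate
39 | (2E,4E)-5-{(1S,4S,6R)-4-[(tert-butyldimethylsilyl)oxy]-2,2,6-trimethyl-7-oxabicyclo[4.1.0]heptan-1-yl}-3-methylpenta-2,4-dienenitrile | N#C/C=C(C)/C=C/[C@@]12O[C@]1(C)C[C@@H](O[Si](C)(C)C(C)(C)C)CC2(C)C | intermediate
40 | (2E,4E)-5-{(1S,4S,6R)-4-[(tert-butyldimethylsilyl)oxy]-2,2,6-trimethyl-7-oxabicyclo[4.1.0]heptan-1-yl}-3-methylpenta-2,4-dienal | O=C/C=C(C)/C=C/[C@@]12O[C@]1(C)C[C@@H](O[Si](C)(C)C(C)(C)C)CC2(C)C | intermediate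
41 | sodium salt of the carbanion of 28 | [Na+].CCOP(=O)(OCC)[CH-]/C(C)=C/I | intermediate
42 | tert-butyl({(1S,4S,6R)-1-[(1E,3E,5E,7E)-8-iodo-3,7-dimethylocta-1,3,5,7-tetraen-1-yl]-2,2,6-trimethyl-7-oxabicyclo[4.1.0]heptan-4-yl}oxy)dimethylsilane | I/C=C(C)/C=C/C=C(C)/C=C/[C@@]12O[C@]1(C)C[C@@H](O[Si](C)(C)C(C)(C)C)CC2(C)C | intermediate
43 | (1S,4S,6R)-1-[(1E,3E,5E,7E)-8-iodo-3,7-dimethylocta-1,3,5,7-tetraen-1-yl]-2,2,6-trimethyl-7-oxabicyclo[4.1.0]heptan-4-ol | I/C=C(C)/C=C/C=C(C)/C=C/[C@@]12O[C@]1(C)C[C@@H](O)CC2(C)C | intermediate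
44 | CNP0251552.1 | CC1=CC(=O)CC(C)(C)[C@H]1CCC1=C/C(=C/C(C)=C/C=C/C=C(C)/C=C/C=C(C)/C=C/[C@@]23O[C@]2(C)C[C@@H](O)CC3(C)C)OC1=O | target

## Step count and risks

Total step count: 25. Longest linear sequence: 11 steps (steps 1–9, 11 and 25; the right-half line, steps 15–25, is equally long).

Steps most likely to fail:

Step 7. The oxidation may attack another allylic position, run on to over-oxidised products, or degrade the iodoalkene under peroxide. Fallback: set out from bromide 6 and bring the ring oxygen in before any iodoalkene exists, carrying it as a silyl-protected allylic alcohol. Allylic oxidation of 6 (CrO3, 3,5-dimethylpyrazole, CH2Cl2) should give bromo enone F1. Luche reduction (NaBH4, CeCl3) gives allylic alcohol F2 (either carbinol epimer serves; the 1,4-cis epimer is drawn), and TBSCl/imidazole gives silyl ether F3. The chemistry of steps 5, 6 and 8 then gives iodo alcohol F4, iodo acid F5 and butenolide F6. HF·pyridine frees diol F7, and MnO2 oxidises both allylic hydroxyls at once, which comes back to the route at aldehyde 18.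

Step 11. Conversion of the sensitive trienal may be incomplete, the E selectivity may erode, and the dienylstannane may lose tin on isolation. Fallback: from 18 use the boron version of the chromium olefination (Cl2CHBpin, CrCl2, LiI, THF) to make the dienyl boronate F8, and join F8 with iodide 43 by Suzuki–Miyaura coupling (Pd(PPh3)4, TlOEt, aqueous THF, rt), which comes back to the route at 44.

Step 25. Transmetalation of the electron-poor stannane may be slow, so that homocoupling and E/Z scrambling of the polyene compete. Fallback: form the same C15'–C14' bond at the alkyne oxidation level. From 18, Seyferth–Gilbert homologation with the Ohira–Bestmann reagent (K2CO3, MeOH, 0 °C, brief) gives dienyne F9. Sonogashira coupling of F9 with 43 (Pd(PPh3)4, CuI, Et3N) gives the 15,15'-didehydro compound F10. Lindlar semi-hydrogenation (Pd/CaCO3 poisoned with Pb(OAc)2, quinoline, H2) gives the (15Z)-isomer F11, and thermal or iodine-catalysed Z-to-E isomerisation comes back to the route at 44.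

Further compounds
F1 | step 7 | (4R)-4-(2-bromoethyl)-3,5,5-trimethylcyclohex-2-en-1-one | BrCC[C@H]1C(C)=CC(=O)CC1(C)C
F2 | step 7 | (1S,4R)-4-(2-bromoethyl)-3,5,5-trimethylcyclohex-2-en-1-ol | BrCC[C@H]1C(C)=C[C@@H](O)CC1(C)C
F3 | step 7 | {[(1S,4R)-4-(2-bromoethyl)-3,5,5-trimethylcyclohex-2-en-1-yl]oxy}(tert-butyl)dimethylsilane | BrCC[C@H]1C(C)=C[C@@H](O[Si](C)(C)C(C)(C)C)CC1(C)C
F4 | step 7 | (2Z)-2-{2-[(1R,4S)-4-[(tert-butyldimethylsilyl)oxy]-2,6,6-trimethylcyclohex-2-en-1-yl]ethyl}-3-iodoprop-2-en-1-ol | OC/C(CC[C@H]1C(C)=C[C@@H](O[Si](C)(C)C(C)(C)C)CC1(C)C)=C\I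
F5 | step 7 | (2Z)-2-{2-[(1R,4S)-4-[(tert-butyldimethylsilyl)oxy]-2,6,6-trimethylcyclohex-2-en-1-yl]ethyl}-3-iodoprop-2-enoic acid | OC(=O)/C(CC[C@H]1C(C)=C[C@@H](O[Si](C)(C)C(C)(C)C)CC1(C)C)=C\I
F6 | step 7 | (5Z)-3-{2-[(1R,4S)-4-[(tert-butyldimethylsilyl)oxy]-2,6,6-trimethylcyclohex-2-en-1-yl]ethyl}-5-[(2E)-4-hydroxy-2-methylbut-2-en-1-ylidene]furan-2(5H)-one | CC1=C[C@@H](O[Si](C)(C)C(C)(C)C)CC(C)(C)[C@H]1CCC1=C/C(=C/C(C)=C/CO)OC1=O
F7 | step 7 | (5Z)-3-{2-[(1R,4S)-4-hydroxy-2,6,6-trimethylcyclohex-2-en-1-yl]ethyl}-5-[(2E)-4-hydroxy-2-methylbut-2-en-1-ylidene]furan-2(5H)-one | CC1=C[C@@H](O)CC(C)(C)[C@H]1CCC1=C/C(=C/C(C)=C/CO)OC1=O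
F8 | step 11 | (5Z)-5-[(2E,4E)-2-methyl-5-(4,4,5,5-tetramethyl-1,3,2-dioxaborolan-2-yl)penta-2,4-dien-1-ylidene]-3-{2-[(1R)-2,6,6-trimethyl-4-oxocyclohex-2-en-1-yl]ethyl}furan-2(5H)-one | CC1=CC(=O)CC(C)(C)[C@H]1CCC1=C/C(=C/C(C)=C/C=C/B2OC(C)(C)C(C)(C)O2)OC1=O
F9 | step 25 | (5Z)-5-[(2E)-2-methylpent-2-en-4-yn-1-ylidene]-3-{2-[(1R)-2,6,6-trimethyl-4-oxocyclohex-2-en-1-yl]ethyl}furan-2(5H)-one | CC1=CC(=O)CC(C)(C)[C@H]1CCC1=C/C(=C/C(C)=C/C#C)OC1=O
F10 | step 25 | 15,15'-didehydro analogue of 44 (C15≡C15' alkyne, all other alkenes as in 44) | CC1=CC(=O)CC(C)(C)[C@H]1CCC1=C/C(=C/C(C)=C/C#C/C=C(C)/C=C/C=C(C)/C=C/[C@@]23O[C@]2(C)C[C@@H](O)CC3(C)C)OC1=O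
F11 | step 25 | (15Z)-isomer of 44 | CC1=CC(=O)CC(C)(C)[C@H]1CCC1=C/C(=C/C(C)=C/C=C\C=C(C)\C=C\C=C(C)\C=C\[C@@]23O[C@]2(C)C[C@@H](O)CC3(C)C)OC1=O
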